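The rate constants were set for the occasion.

Target formation and decomposition compete for the same reagent in the reaction phase, and the quotient of their rates contains c(substrate) but not c(reagent in the reaction phase).

substrate 0.50 mM; reagent in the second phase 0.525 mM; time 2.5 s; volume of the second phase over the first 0.25

    reagent in the reaction phase → decomposed reagent (k1 = 0.623 s⁻¹)
    substrate + reagent in the reaction phase → target (k2 = 900 M⁻¹ s⁻¹)
    reagent in the reaction phase ⇌ reagent in the second phase, rate k3*([reagent in the reaction phase] - [reagent in the second phase]/K3) per volume of the first phase (K3 = 14, k3 = 1.67 s⁻¹)
    reagent in the reaction phase + target → over-reaction product (k4 = 1180 M⁻¹ s⁻¹)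
    substrate ⇌ dormant form (K5 = 2.10, k5 = 0.486 s⁻¹)

- in the second phase: reagent in the second phase; everything else is in the first
- charges count per volume of the first phase; a concentration in a rate is the amount of a species over the volume of its own phase; every rate counts per litre of the first phase
- run time (flask): 2.5 s

- target at 2.5 s, in percent of the substrate charged
- the change that raises the amount of target at 2.5 s, in percent of the substrate charged most ("none" if none brings more than 2 percentage points) (Tuesday's / Thursday's / none)
- amount of target at 2.5 s, in percent of the substrate charged, after Thursday's

I first take the substrate as relaxing towards the dormant form by that step alone, with rate constant 0.717 s⁻¹. This gives a mean c(substrate) of 0.319 mM up to 2.5 s. The rate of target formation over the rate of decomposition at that mean is what I call the reagent split, a selectivity factor: 0.460.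

For the amount, I hold c(reagent in the second phase) at its charge, 2.10 mM in its own volume. Feed against first-order losses then gives a plateau of 0.0971 mM, reached after a lag of 0.388 s. So I commit to y = 11.8%, or 11.8% by the short method. Doubling the transfer coefficient multiplies the plateau by 1.21, while doubling the reservoir multiplies it by 2, so I choose Thursday's, with yb below 23.5%.

The forecast gives 7.8% (6.8% to 8.8%), lower than mine, then 11.6% (10% to 13.2%) and Thursday's, holding that “Doubling the reservoir nearly doubles the reagent level”.

The flask gives y = 7.36%, yb = 12.5% and Thursday's, which adds 5.1 percentage points against 1.4 points for Tuesday's.

In this flask at 0.708 s, decomposition uses reagent in the reaction phase 2.0 times as fast as target formation does. At 2.50 s, target plus over-reaction product over decomposed reagent reads 0.417.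

In the neighbour with 1.2 mM of substrate, mean c(substrate) scales with the charge, so the split becomes 1.11. The computed reading there is 1.02, with target at 6.52% of that charge.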